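**Retrosynthetic overview**

- Target ⇐ Wharton transposition of a (2R,3S)-2,3-epoxy aldehyde at the head (C3 set by Sharpless epoxidation); the CHBr–CMe2Cl tail ⇐ terminal prenyl alkene via Shi epoxide, HBr opening and a 1,2-bromine shift.
- 7-Oxabicyclo[2.2.1]heptane core ⇐ one Lewis-acid cascade of (10S,11S)-10,11-epoxygeranylgeranyl acetate: C6–C11 bond (cyclohexane ring), then C7–O bond (oxygen bridge); C6, C7 and C11 all follow from the epoxide.
- Epoxide ⇐ Sharpless epoxidation of (10E)-12-hydroxyfarnesyl acetate, then copper-catalysed coupling of its triflate with prenylmagnesium chloride (C12–C13 bond).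
- Carbon skeleton ⇐ (2E,6E)-farnesol (C1–C12) + prenylmagnesium chloride (C13–C15).
- Ring order: carbocycle first, ether bridge second, both in step 5; no other step makes or breaks a ring of the target.

Convention used throughout: chain carbons are numbered C1–C15 as in geranylgeraniol (C1 carries the oxygen of farnesol); in the target C1=C2 is the vinyl group, C3 the carbinol, C6/C7/C10/C11 the ring carbons, C14 bears Br and C15 bears Cl.

**Step 1**
Reactants: 1 (2E,6E)-farnesol
Product: 2 (2E,6E)-farnesyl acetate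
Conditions: Ac2O, pyridine, 4-(dimethylamino)pyridine (cat.), 0 °C → rt
Reagents that add atoms: acetic anhydride, CC(=O)OC(C)=O
Why: O-acylation (nucleophilic acyl substitution) masks C1–OH and makes C2=C3 an electron-poor allylic acetate alkene that stays out of steps 2–8; no stereocentre is formed.

**Step 2**
Reactants: 2 (2E,6E)-farnesyl acetate
Product: 3 (2E,6E,10E)-12-hydroxy-3,7,11-trimethyldodeca-2,6,10-trien-1-yl acetate
Conditions: SeO2 (0.2 equiv), t-BuOOH, 2-hydroxybenzoic acid (cat.), CH2Cl2, rt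
Reagents that add atoms: tert-butyl hydroperoxide, CC(C)(C)OO; selenium dioxide, O=[Se]=O (oxygen carrier)
Why: Sharpless–Umbreit catalytic SeO2 allylic oxidation (ene reaction then [2,3]-shift) attacks the (E)-methyl of the terminal, most electron-rich trisubstituted alkene and keeps the (10E) geometry.

**Step 3**
Reactants: 3 (2E,6E,10E)-12-hydroxyfarnesyl acetate
Product: 4 (2E,6E)-9-[(2S,3S)-3-(hydroxymethyl)-3-methyloxiran-2-yl]-3,7-dimethylnona-2,6-dien-1-yl acetate
Conditions: Ti(OiPr)4 (10 mol %), diethyl L-(+)-tartrate (13 mol %), t-BuOOH, 4 Å MS, CH2Cl2, −20 °C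
Reagents that add atoms: tert-butyl hydroperoxide, CC(C)(C)OO
Why: Sharpless asymmetric epoxidation touches only the alkene of the single free allylic alcohol, and L-(+)-tartrate delivers oxygen to the face that gives the (10S,11S)-epoxide (reagent control).

**Step 4**
Reactants: 4 epoxy alcohol; 5 prenylmagnesium chloride (Me2C=CHCH2MgCl)
Product: 8 (2E,6E)-3,7-dimethyl-9-[(2S,3S)-3-methyl-3-(4-methylpent-3-en-1-yl)oxiran-2-yl]nona-2,6-dien-1-yl acetate, via lithium alkoxide 6 (not isolated), via primary triflate 7 (not isolated)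
Conditions: n-BuLi (1.0 equiv), Et2O, −78 °C; Tf2O, −78 °C; then 5 (1.5 equiv), Li2CuCl4 (5 mol %), THF, −78 → −40 °C
Reagents that add atoms: n-butyllithium, [Li]CCCC (Li of 6 only); trifluoromethanesulfonic anhydride, O=S(=O)(OS(=O)(=O)C(F)(F)F)C(F)(F)F (CF3SO2 of 7 only)
Why: O-triflation of the alkoxide and copper-catalysed sp3–sp3 cross-coupling (Kochi–Schlosser type) of the primary triflate with the Grignard reagent at its unhindered CH2 terminus forge C12–C13 at −78 °C, leaving the acetate and both epoxide stereocentres untouched.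

**Step 5**
Reactants: 8 (10S,11S)-10,11-epoxygeranylgeranyl acetate
Product: 9 (2E)-5-[(1R,2S,3S,4S)-1,3-dimethyl-3-(4-methylpent-3-en-1-yl)-7-oxabicyclo[2.2.1]heptan-2-yl]-3-methylpent-2-en-1-yl acetate
Conditions: BF3·OEt2 (0.5 equiv), CH2Cl2 (0.005 M), −78 °C
Reagents that add atoms: none
Why: Epoxide-initiated cation–olefin cyclisation (biomimetic epoxy-polyene cyclisation): C6 of the (6E) alkene attacks C11 of the activated epoxide anti to oxygen through a chair transition state, closing the cyclohexane ring and setting C11 (inversion) and C6, and the C10 oxygen then captures the tertiary C7 cation to close the oxygen bridge, so C6, C7 and C11 derive from the (10S,11S)-epoxide while the acetate-deactivated C2=C3 and the remote prenyl alkene stay out.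

**Step 6**
Reactants: 9 bicyclic acetate
Product: 10 (2E)-5-[(1R,2S,3S,4S)-3-{2-[(2R)-3,3-dimethyloxiran-2-yl]ethyl}-1,3-dimethyl-7-oxabicyclo[2.2.1]heptan-2-yl]-3-methylpent-2-en-1-yl acetate
Conditions: 1,2:4,5-di-O-isopropylidene-β-D-erythro-2,3-hexodiulo-2,6-pyranose (D-fructose-derived Shi ketone, 0.3 equiv), KHSO5 (as 2KHSO5·KHSO4·K2SO4), K2CO3, Bu4NHSO4 (cat.), MeCN/CH2(OMe)2/aq. Na2B4O7–Na2EDTA, 0 °C
Reagents that add atoms: potassium peroxymonosulfate, [K+].[O-]S(=O)(=O)OO
Why: Shi asymmetric epoxidation (chiral dioxirane, spiro transition state) reacts only at the electron-rich prenyl alkene, since C2=C3 is deactivated by the allylic acetate, and the D-fructose-derived ketone gives the (14R)-epoxide by reagent control.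

**Step 7**
Reactants: 10 tail epoxide
Product: 11 (2E)-5-[(1R,2S,3S,4S)-3-[(3R)-4-bromo-3-hydroxy-4-methylpentyl]-1,3-dimethyl-7-oxabicyclo[2.2.1]heptan-2-yl]-3-methylpent-2-en-1-yl acetate
Conditions: 48% aq. HBr (1.1 equiv), Et2O, −20 °C
Reagents that add atoms: hydrogen bromide, Br
Why: Acid-mediated epoxide ring opening (SN1-like, Markovnikov) places bromide at the tertiary C15 without breaking the C14–O bond, so the (14R) carbinol configuration is kept.

**Step 8**
Reactants: 11 bromohydrin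
Product: 12 (2E)-5-[(1R,2S,3S,4S)-3-[(3S)-3-bromo-4-chloro-4-methylpentyl]-1,3-dimethyl-7-oxabicyclo[2.2.1]heptan-2-yl]-3-methylpent-2-en-1-yl acetate
Conditions: SOCl2 (1.5 equiv), pyridine (3 equiv), CH2Cl2, −40 → 0 °C
Reagents that add atoms: thionyl chloride, ClS(Cl)=O
Why: Proposed new method: anchimerically assisted deoxychlorination with 1,2-bromine shift, in which the chlorosulfite of the C14 hydroxyl is displaced from the back by the neighbouring C15 bromine to give a bromonium ion (inversion at C14) that chloride opens at the tertiary C15, giving the (14S)-bromide and the C15 chloride; the closest known reactions are the deoxychlorination of trans-2-bromocycloalkanols through bromonium ions and the stereospecific chloride capture of enantiopure bromonium ions generated from β-bromo sulfonates.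

**Step 9**
Reactants: 12 bromochloro acetate
Product: 13 (2E)-5-[(1R,2S,3S,4S)-3-[(3S)-3-bromo-4-chloro-4-methylpentyl]-1,3-dimethyl-7-oxabicyclo[2.2.1]heptan-2-yl]-3-methylpent-2-en-1-ol
Conditions: K2CO3 (0.3 equiv), MeOH, 0 °C
Reagents that add atoms: none
Why: Base-catalysed transesterification (methanolysis) removes the acetate, and the hindered secondary bromide and tertiary chloride do not react with catalytic carbonate at 0 °C; no stereocentre is touched.

**Step 10**
Reactants: 13 allylic alcohol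
Product: 14 [(2S,3S)-3-{2-[(1R,2S,3S,4S)-3-[(3S)-3-bromo-4-chloro-4-methylpentyl]-1,3-dimethyl-7-oxabicyclo[2.2.1]heptan-2-yl]ethyl}-3-methyloxiran-2-yl]methanol
Conditions: Ti(OiPr)4 (10 mol %), diethyl L-(+)-tartrate (13 mol %), t-BuOOH, 4 Å MS, CH2Cl2, −20 °C
Reagents that add atoms: tert-butyl hydroperoxide, CC(C)(C)OO
Why: Sharpless asymmetric epoxidation of the (2E)-allylic alcohol with L-(+)-tartrate gives the (2S,3S)-epoxy alcohol by reagent control (same sense as geraniol), which fixes the future C3 carbinol configuration.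

**Step 11**
Reactants: 14 epoxy alcohol
Product: 16 target, via epoxy aldehyde 15 (not isolated)
Conditions: 2,2,6,6-tetramethylpiperidin-1-oxyl (10 mol %), PhI(OAc)2 (1.1 equiv), CH2Cl2, rt; then MeOH, N2H4·H2O (3 equiv), 0 °C → rt
Reagents that add atoms: none
Why: Nitroxyl-catalysed alcohol oxidation followed by Wharton transposition (hydrazone formation, epoxide opening to an alkenyl diazene, loss of N2) converts the epoxy aldehyde into CH2=CH–C(OH)(CH3)– with the C3–O bond intact, so the (3S) carbinol results, and hydrazine at 0 °C leaves the halides and the ether bridge alone.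

**Compound list**

1 | (2E,6E)-farnesol | OC/C=C(\C)CC/C=C(\C)CCC=C(C)C | starting material
2 | (2E,6E)-farnesyl acetate | CC(=O)OC/C=C(\C)CC/C=C(\C)CCC=C(C)C | intermediate
3 | (2E,6E,10E)-12-hydroxy-3,7,11-trimethyldodeca-2,6,10-trien-1-yl acetate | CC(=O)OC/C=C(\C)CC/C=C(\C)CC/C=C(\C)CO | intermediate
4 | (2E,6E)-9-[(2S,3S)-3-(hydroxymethyl)-3-methyloxiran-2-yl]-3,7-dimethylnona-2,6-dien-1-yl acetate | CC(=O)OC/C=C(\C)CC/C=C(\C)CC[C@@H]1O[C@@]1(C)CO | intermediate
5 | prenylmagnesium chloride (3-methylbut-2-en-1-ylmagnesium chloride) | CC(C)=CC[Mg]Cl | starting material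
6 | lithium alkoxide of 4 (O–Li in place of O–H at C12) | CC(=O)OC/C=C(\C)CC/C=C(\C)CC[C@@H]1O[C@@]1(C)C[O-].[Li+] | intermediate
7 | (2E,6E)-3,7-dimethyl-9-[(2S,3S)-3-methyl-3-{[(trifluoromethylsulfonyl)oxy]methyl}oxiran-2-yl]nona-2,6-dien-1-yl acetate | CC(=O)OC/C=C(\C)CC/C=C(\C)CC[C@@H]1O[C@@]1(C)COS(=O)(=O)C(F)(F)F | intermediate
8 | (2E,6E)-3,7-dimethyl-9-[(2S,3S)-3-methyl-3-(4-methylpent-3-en-1-yl)oxiran-2-yl]nona-2,6-dien-1-yl acetate | CC(=O)OC/C=C(\C)CC/C=C(\C)CC[C@@H]1O[C@@]1(C)CCC=C(C)C | intermediate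
9 | (2E)-5-[(1R,2S,3S,4S)-1,3-dimethyl-3-(4-methylpent-3-en-1-yl)-7-oxabicyclo[2.2.1]heptan-2-yl]-3-methylpent-2-en-1-yl acetate | CC(=O)OC/C=C(\C)CC[C@H]1[C@](C)(CCC=C(C)C)[C@@H]2CC[C@@]1(C)O2 | intermediate
10 | (2E)-5-[(1R,2S,3S,4S)-3-{2-[(2R)-3,3-dimethyloxiran-2-yl]ethyl}-1,3-dimethyl-7-oxabicyclo[2.2.1]heptan-2-yl]-3-methylpent-2-en-1-yl acetate | CC(=O)OC/C=C(\C)CC[C@H]1[C@](C)(CC[C@H]3OC3(C)C)[C@@H]2CC[C@@]1(C)O2 | intermediate
11 | (2E)-5-[(1R,2S,3S,4S)-3-[(3R)-4-bromo-3-hydroxy-4-methylpentyl]-1,3-dimethyl-7-oxabicyclo[2.2.1]heptan-2-yl]-3-methylpent-2-en-1-yl acetate | CC(=O)OC/C=C(\C)CC[C@H]1[C@](C)(CC[C@@H](O)C(C)(C)Br)[C@@H]2CC[C@@]1(C)O2 | intermediate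
12 | (2E)-5-[(1R,2S,3S,4S)-3-[(3S)-3-bromo-4-chloro-4-methylpentyl]-1,3-dimethyl-7-oxabicyclo[2.2.1]heptan-2-yl]-3-methylpent-2-en-1-yl acetate | CC(=O)OC/C=C(\C)CC[C@H]1[C@](C)(CC[C@H](Br)C(C)(C)Cl)[C@@H]2CC[C@@]1(C)O2 | intermediate
13 | (2E)-5-[(1R,2S,3S,4S)-3-[(3S)-3-bromo-4-chloro-4-methylpentyl]-1,3-dimethyl-7-oxabicyclo[2.2.1]heptan-2-yl]-3-methylpent-2-en-1-ol | OC/C=C(\C)CC[C@H]1[C@](C)(CC[C@H](Br)C(C)(C)Cl)[C@@H]2CC[C@@]1(C)O2 | intermediate
14 | [(2S,3S)-3-{2-[(1R,2S,3S,4S)-3-[(3S)-3-bromo-4-chloro-4-methylpentyl]-1,3-dimethyl-7-oxabicyclo[2.2.1]heptan-2-yl]ethyl}-3-methyloxiran-2-yl]methanol | OC[C@@H]3O[C@@]3(C)CC[C@H]1[C@](C)(CC[C@H](Br)C(C)(C)Cl)[C@@H]2CC[C@@]1(C)O2 | intermediate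
15 | (2R,3S)-3-{2-[(1R,2S,3S,4S)-3-[(3S)-3-bromo-4-chloro-4-methylpentyl]-1,3-dimethyl-7-oxabicyclo[2.2.1]heptan-2-yl]ethyl}-3-methyloxirane-2-carbaldehyde | O=C[C@@H]3O[C@@]3(C)CC[C@H]1[C@](C)(CC[C@H](Br)C(C)(C)Cl)[C@@H]2CC[C@@]1(C)O2 | intermediate
16 | (3S)-5-[(1R,2S,3S,4S)-3-[(3S)-3-bromo-4-chloro-4-methylpentyl]-1,3-dimethyl-7-oxabicyclo[2.2.1]heptan-2-yl]-3-methylpent-1-en-3-ol | C=C[C@@](C)(O)CC[C@H]1[C@](C)(CC[C@H](Br)C(C)(C)Cl)[C@@H]2CC[C@@]1(C)O2 | target

**Step count and risks**

Total step count: 11. Longest linear sequence: 11 steps from (2E,6E)-farnesol (the Grignard reagent 5 is purchased).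

The three steps most likely to fail:

Step 5 (cascade). The C7 cation can also lose a proton, suffer a hydride shift to a ketone, or be attacked by C2=C3, so the bicyclic ether may be only a moderate part of the product mixture. Fallback: setting out from 8, methylaluminium dichloride (MeAlCl2, CH2Cl2, −78 °C) stops the same stereospecific cation–olefin cyclisation at the monocyclic stage by proton loss and gives the exocyclic-methylene cyclohexanol F1. N-Iodosuccinimide (CH2Cl2, 0 °C) then closes the ether bridge by 5-exo iodoetherification (oxygen to C7) to the iodomethyl oxabicycle F2. Bu3SnH with azobisisobutyronitrile (toluene, 80 °C) removes the iodine, and the sequence comes back to the route at 9.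

Step 4 (C12–C13 coupling). The triflate carbon is flanked by a fully substituted epoxide carbon, the allylic Grignard reagent can couple through its γ-carbon, and the allylic acetate is a second electrophile. Fallback: setting out from 4, triflate 7 is made as in step 4 and alkylated with lithiated 3-methylbut-2-en-1-yl phenyl sulfone (from the sulfone and n-BuLi, THF, −78 °C), which reacts only at its sulfonyl-bearing carbon, to give the C13 phenyl sulfone F3. Sodium amalgam, Na(Hg), with Na2HPO4 in MeOH/THF at −20 °C removes the sulfonyl group, and the sequence comes back at 8.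

Step 8 (bromine shift). Elimination of the tertiary bromide or chloride attack at C14 could compete with the bromonium pathway. Fallback: setting out from 10, HCl (Et2O, −20 °C) opens the epoxide at C15 to the chlorohydrin F4, and an Appel bromination (PPh3, CBr4, CH2Cl2, 0 °C) replaces the C14 hydroxyl by bromide with direct SN2 inversion; the sequence comes back at 12.

**Further compounds**

F1 | step 5 | (2E)-5-[(1R,2S,3S)-3-hydroxy-2-methyl-6-methylidene-2-(4-methylpent-3-en-1-yl)cyclohexyl]-3-methylpent-2-en-1-yl acetate | CC(=O)OC/C=C(\C)CC[C@H]1[C@](C)(CCC=C(C)C)[C@@H](O)CCC1=C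
F2 | step 5 | (2E)-5-[(1R,2S,3S,4S)-1-(iodomethyl)-3-methyl-3-(4-methylpent-3-en-1-yl)-7-oxabicyclo[2.2.1]heptan-2-yl]-3-methylpent-2-en-1-yl acetate | CC(=O)OC/C=C(\C)CC[C@H]1[C@](C)(CCC=C(C)C)[C@@H]2CC[C@@]1(CI)O2
F3 | step 4 | (2E,6E)-3,7-dimethyl-9-[(2S,3S)-3-methyl-3-[4-methyl-2-(phenylsulfonyl)pent-3-en-1-yl]oxiran-2-yl]nona-2,6-dien-1-yl acetate (both epimers at the sulfonyl carbon) | CC(=O)OC/C=C(\C)CC/C=C(\C)CC[C@@H]1O[C@@]1(C)CC(C=C(C)C)S(=O)(=O)c1ccccc1
F4 | step 8 | (2E)-5-[(1R,2S,3S,4S)-3-[(3R)-4-chloro-3-hydroxy-4-methylpentyl]-1,3-dimethyl-7-oxabicyclo[2.2.1]heptan-2-yl]-3-methylpent-2-en-1-yl acetate | CC(=O)OC/C=C(\C)CC[C@H]1[C@](C)(CC[C@@H](O)C(C)(C)Cl)[C@@H]2CC[C@@]1(C)O2
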